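The hydroxylated ring of the central naphthol (ring B) is traced back to two pieces, a benzocyclobutenone and an alkenyllithium. The key step exploits that ring's substitution pattern: oxygen on C1 beside the methoxy-bearing C8/C8a edge, unit A on C2, hydrogen on C3 and unit C on C4. C1, C8a, C4a and C4 come from an 8-aryl-5-methoxybenzocyclobutenone, C2 and C3 from a 1-arylvinyllithium. In one operation, carbonyl addition forms C1–C2, and alkoxide-driven 4π ring opening followed by 6π electrocyclization forms C3–C4, closing the ring as a 2,4-diaryl-1-tetralone. Both partners derive from one MOM-protected 4-bromo-8-methoxy-1-naphthol; the cyclobutenone arises from a 3-methoxybenzyne [2+2] cycloaddition.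

Key step: step 12

Remark: ring B is the central 8-methoxynaphthalen-1-ol, and units A and C are the 4-hydroxy-5-methoxynaphthalen-1-yl groups on its C2 and C4. "Ar" stands for 5-methoxy-4-(methoxymethoxy)naphthalen-1-yl. The target has no stereocentre and its biaryl axes are not specified, so all sp3 intermediates are carried as racemates or diastereomer mixtures.

Step 1
Reactants: 1 3-methoxyphenol
Product: 2 1-methoxy-3-(methoxymethoxy)benzene
Conditions: NaH, DMF, 0 °C; MOMCl, 0 °C to rt
Reagents that add atoms: chloromethyl methyl ether, COCCl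
Why: Williamson-type O-alkylation of the sodium phenoxide by the reactive α-chloro ether should install the acetal that directs the next metalation.

Step 2
Reactants: 2 1-methoxy-3-(methoxymethoxy)benzene
Product: 5 2-iodo-3-methoxyphenol, via 2-lithio aryl ether 3 (not isolated), via 2-iodo MOM ether 4 (not isolated)
Conditions: n-BuLi, THF, 0 °C; I2, –78 °C to rt; aq. Na2S2O3 work-up; crude in HCl, MeOH, 50 °C
Reagents that add atoms: iodine, [I][I]
Why: Directed ortho-metalation should occur at C2, the position flanked and activated by both oxygen groups, iodinolysis then traps the aryllithium, and acid-catalysed acetal methanolysis frees the phenol.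

Step 3
Reactants: 5 2-iodo-3-methoxyphenol
Product: 6 2-iodo-3-methoxyphenyl trifluoromethanesulfonate
Conditions: Tf2O, pyridine, CH2Cl2, 0 °C
Reagents that add atoms: trifluoromethanesulfonic anhydride, O=S(=O)(OS(=O)(=O)C(F)(F)F)C(F)(F)F
Why: O-sulfonylation of the phenol with the anhydride and an amine base is a standard triflate formation and puts the leaving group next to the iodine, as the aryne generation needs.

Step 4
Reactants: 7 naphthalene-1,8-diol
Product: 8 8-methoxynaphthalen-1-ol
Conditions: MeI (1.05 equiv), K2CO3, acetone, reflux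
Reagents that add atoms: iodomethane, CI
Why: Williamson O-methylation should stop at the monoether because the remaining hydroxyl is held in a peri hydrogen bond to the new methoxy oxygen and is too weakly acidic for carbonate.

Step 5
Reactants: 8 8-methoxynaphthalen-1-ol
Product: 9 4-bromo-8-methoxynaphthalen-1-ol
Conditions: NBS (1.0 equiv), MeCN, –20 °C to 0 °C
Reagents that add atoms: N-bromosuccinimide, O=C1CCC(=O)N1Br
Why: Electrophilic aromatic bromination is expected at C4, the α-position para to the free hydroxyl, since the phenol activates its ring more strongly than the methoxy group activates the other.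

Step 6
Reactants: 9 4-bromo-8-methoxynaphthalen-1-ol
Product: 10 1-bromo-5-methoxy-4-(methoxymethoxy)naphthalene
Conditions: NaH, DMF, 0 °C; MOMCl, 0 °C to rt
Reagents that add atoms: chloromethyl methyl ether, COCCl
Why: Irreversible deprotonation breaks the peri hydrogen bond and Williamson-type alkylation of the naphthoxide then gives the acetal, which tolerates every organometallic step that follows.

Step 7
Reactants: 10 1-bromo-5-methoxy-4-(methoxymethoxy)naphthalene
Product: 11 tert-butyl 2-[5-methoxy-4-(methoxymethoxy)naphthalen-1-yl]acetate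
Conditions: BrZnCH2CO2t-Bu (1.5 equiv), Pd2(dba)3, XPhos, THF, 60 °C
Reagents that add atoms: (2-tert-butoxy-2-oxoethyl)zinc bromide, CC(C)(C)OC(=O)C[Zn]Br
Why: Negishi-type palladium-catalysed coupling of the aryl bromide with the zinc ester enolate (Reformatsky reagent) runs through oxidative addition, transmetalation and reductive elimination under essentially neutral conditions, so the arylacetate should form without a strong base that could enolize the product and lead to diarylation or Claisen condensation.

Step 8
Reactants: 11 tert-butyl 2-[5-methoxy-4-(methoxymethoxy)naphthalen-1-yl]acetate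
Product: 13 tert-butyl({1-tert-butoxy-2-[5-methoxy-4-(methoxymethoxy)naphthalen-1-yl]ethenyl}oxy)dimethylsilane (E/Z mixture), via lithium ester enolate 12 (not isolated)
Conditions: LiN(i-Pr)2, THF, –78 °C; t-BuMe2SiCl, DMPU, –78 °C to rt
Reagents that add atoms: tert-butyl(chloro)dimethylsilane, CC(C)(C)[Si](C)(C)Cl
Why: Kinetic deprotonation of the benzylic ester α-position and O-silylation of the enolate, favoured over C-silylation by the bulky silyl chloride and the polar cosolvent, should give the ketene silyl acetal, whose alkene geometry is of no consequence.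

Step 9
Reactants: 13 tert-butyl({1-tert-butoxy-2-[5-methoxy-4-(methoxymethoxy)naphthalen-1-yl]ethenyl}oxy)dimethylsilane; 6 2-iodo-3-methoxyphenyl trifluoromethanesulfonate
Product: 16 5-methoxy-8-[5-methoxy-4-(methoxymethoxy)naphthalen-1-yl]bicyclo[4.2.0]octa-1,3,5-trien-7-one (racemic), via 3-methoxybenzyne 14 (not isolated), via silyl tert-butyl ketal 15 (not isolated)
Conditions: n-BuLi, THF, –78 °C; then aq. HF, MeCN, 0 °C
Reagents that add atoms: none
Why: Iodine–lithium exchange and loss of triflate release the aryne, which undergoes a polar [2+2] cycloaddition with the ketene silyl acetal in which the nucleophilic alkene carbon attacks the aryne carbon remote from the methoxy group so that the developing aryl anion sits beside that inductively withdrawing group and closes onto the oxocarbenium carbon, placing the masked carbonyl next to the methoxy-bearing carbon, and fluoride-assisted ketal hydrolysis then unveils the ketone under conditions too mild to cleave the aryl acetal.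

Step 10
Reactants: 10 1-bromo-5-methoxy-4-(methoxymethoxy)naphthalene
Product: 18 1-ethynyl-5-methoxy-4-(methoxymethoxy)naphthalene, via silylalkyne 17 (not isolated)
Conditions: Me3SiC≡CH, Pd(PPh3)2Cl2, CuI, Et3N, 70 °C; then K2CO3, MeOH, rt
Reagents that add atoms: ethynyltrimethylsilane, C#C[Si](C)(C)C
Why: Sonogashira coupling of the aryl bromide with the silyl-capped acetylene followed by base-catalysed methanolysis of the C–Si bond should give the terminal alkyne, all other groups being inert to these mildly basic conditions.

Step 11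
Reactants: 18 1-ethynyl-5-methoxy-4-(methoxymethoxy)naphthalene
Product: 20 1-(1-bromoethenyl)-5-methoxy-4-(methoxymethoxy)naphthalene, via α-alkenylalane 19 (not isolated)
Conditions: i-Bu2AlH, Ni(dppp)Cl2 (3 mol%), THF, 0 °C to rt; then NBS, 0 °C
Reagents that add atoms: N-bromosuccinimide, O=C1CCC(=O)N1Br
Why: Nickel-catalysed α-selective (Markovnikov) hydroalumination places aluminium on the internal carbon of the terminal arylacetylene and bromodealumination then occurs at that carbon, so the 1-bromoalkene should form without any protic acid that would cleave the acetal.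

Step 12
Reactants: 20 1-(1-bromoethenyl)-5-methoxy-4-(methoxymethoxy)naphthalene; 16 5-methoxy-8-[5-methoxy-4-(methoxymethoxy)naphthalen-1-yl]bicyclo[4.2.0]octa-1,3,5-trien-7-one
Product: 25 8-methoxy-2,4-bis[5-methoxy-4-(methoxymethoxy)naphthalen-1-yl]-3,4-dihydronaphthalen-1(2H)-one (racemic diastereomer mixture), via vinyllithium 21 (not isolated), via cyclobutenoxide 22 (not isolated), via o-quinodimethane enolate 23 (not isolated), via tetralone enolate 24 (not isolated)
Conditions: t-BuLi (2 equiv), THF, –78 °C; then 16, –78 °C to rt; aq. NH4Cl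
Reagents that add atoms: none
Why: Bromine–lithium exchange gives vinyllithium 21, whose aryl-bearing carbon adds to the strained carbonyl of 16 (C1–C2); the resulting alkoxide 22 undergoes oxy-anion-accelerated conrotatory 4π opening of the C7–C8 bond to o-quinodimethane 23, in which the two exocyclic double bonds and the vinyl group make a hexatriene that closes thermally (C3–C4), restoring the benzene ring and leaving enolate 24 for protonation on work-up. The closest known reaction type is the addition of alkenyllithiums to benzocyclobutenones with alkoxide-accelerated electrocyclic ring expansion to tetralones and naphthols. The six-membered carbocycle closes by disrotatory 6π electrocyclization (seen ionically, a 6-endo attack of the benzylic carbanion terminus on the enone terminus), a thermally allowed pericyclic closure. The new stereocentres C4 (set by the triene geometry and the disrotatory closure, without absolute control) and C2 (set by uncontrolled protonation of 24) are accepted as a mixture because both become sp2 in step 13. The step needs 1,2-addition to win over α-deprotonation, which the substrate secures because its enolate would be an antiaromatic benzocyclobutadiene while the ring-strained carbonyl is highly electrophilic, and it needs the right torquoselectivity, which the strongly donating oxido group secures by rotating outward and so turning the vinyl group inward toward C4.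

Step 13
Reactants: 25 8-methoxy-2,4-bis[5-methoxy-4-(methoxymethoxy)naphthalen-1-yl]-3,4-dihydronaphthalen-1(2H)-one
Product: 29 8-methoxy-2,4-bis[5-methoxy-4-(methoxymethoxy)naphthalen-1-yl]naphthalen-1-ol, via potassium enolate 26 (not isolated), via α-bromo ketone 27 (not isolated), via 4H-naphthalenone 28 (not isolated)
Conditions: KN(SiMe3)2 (1.05 equiv), THF, –78 °C; NBS (1.0 equiv), –78 °C; DBU, –78 °C to rt; aq. NH4Cl
Reagents that add atoms: none
Why: Deprotonation of the isolated tetralone with the potassium amide gives a reactive potassium enolate whose α-bromination at C2, followed by base-induced dehydrobromination (E2 toward C3) and prototropic tautomerization of the resulting 4H-naphthalenone, should aromatize ring B in a medium that stays basic, so the acetals survive, the new naphthol never meets a strong oxidant, and both sp3 stereocentres disappear.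

Step 14
Reactants: 29 8-methoxy-2,4-bis[5-methoxy-4-(methoxymethoxy)naphthalen-1-yl]naphthalen-1-ol
Product: 30 2,4-bis(4-hydroxy-5-methoxynaphthalen-1-yl)-8-methoxynaphthalen-1-ol (CNP0528831.0)
Conditions: HCl, MeOH/THF, 45 °C, degassed, under argon
Reagents that add atoms: none
Why: Acid-catalysed acetal methanolysis should remove both methoxymethyl ethers while the aryl methyl ethers and biaryl bonds are inert, and exclusion of air protects the electron-rich trinaphthol.

Compound list
1 | 3-methoxyphenol | COc1cccc(O)c1 | starting material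
2 | 1-methoxy-3-(methoxymethoxy)benzene | COCOc1cccc(OC)c1 | intermediate
3 | [2-methoxy-6-(methoxymethoxy)phenyl]lithium | [Li]c1c(OC)cccc1OCOC | intermediate (not isolated)
4 | 2-iodo-1-methoxy-3-(methoxymethoxy)benzene | COCOc1cccc(OC)c1I | intermediate (not isolated)
5 | 2-iodo-3-methoxyphenol | COc1cccc(O)c1I | intermediate
6 | 2-iodo-3-methoxyphenyl trifluoromethanesulfonate | COc1cccc(OS(=O)(=O)C(F)(F)F)c1I | intermediate
7 | naphthalene-1,8-diol | Oc1cccc2cccc(O)c12 | starting material
8 | 8-methoxynaphthalen-1-ol | COc1cccc2cccc(O)c12 | intermediate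
9 | 4-bromo-8-methoxynaphthalen-1-ol | COc1cccc2c(Br)ccc(O)c12 | intermediate
10 | 1-bromo-5-methoxy-4-(methoxymethoxy)naphthalene | COCOc1ccc(Br)c2cccc(OC)c12 | intermediate
11 | tert-butyl 2-[5-methoxy-4-(methoxymethoxy)naphthalen-1-yl]acetate | COCOc1ccc(CC(=O)OC(C)(C)C)c2cccc(OC)c12 | intermediate
12 | lithium 1-tert-butoxy-2-[5-methoxy-4-(methoxymethoxy)naphthalen-1-yl]ethen-1-olate (enolate of 11) | COCOc1ccc(C=C(O[Li])OC(C)(C)C)c2cccc(OC)c12 | intermediate (not isolated)
13 | tert-butyl({1-tert-butoxy-2-[5-methoxy-4-(methoxymethoxy)naphthalen-1-yl]ethenyl}oxy)dimethylsilane (E/Z mixture) | COCOc1ccc(C=C(OC(C)(C)C)O[Si](C)(C)C(C)(C)C)c2cccc(OC)c12 | intermediate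
14 | 3-methoxybenzyne (1-methoxycyclohexa-1,3-dien-5-yne) | COC1=CC=CC#C1 | intermediate (not isolated)
15 | tert-butyl({7-tert-butoxy-5-methoxy-8-[5-methoxy-4-(methoxymethoxy)naphthalen-1-yl]bicyclo[4.2.0]octa-1,3,5-trien-7-yl}oxy)dimethylsilane (racemic diastereomer mixture) | COc1cccc2c1C(OC(C)(C)C)(O[Si](C)(C)C(C)(C)C)C2c1ccc(OCOC)c2c(OC)cccc12 | intermediate (not isolated)
16 | 5-methoxy-8-[5-methoxy-4-(methoxymethoxy)naphthalen-1-yl]bicyclo[4.2.0]octa-1,3,5-trien-7-one (racemic) | COc1cccc2c1C(=O)C2c1ccc(OCOC)c2c(OC)cccc12 | intermediate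
17 | {[5-methoxy-4-(methoxymethoxy)naphthalen-1-yl]ethynyl}trimethylsilane | COCOc1ccc(C#C[Si](C)(C)C)c2cccc(OC)c12 | intermediate (not isolated)
18 | 1-ethynyl-5-methoxy-4-(methoxymethoxy)naphthalene | C#Cc1ccc(OCOC)c2c(OC)cccc12 | intermediate
19 | {1-[5-methoxy-4-(methoxymethoxy)naphthalen-1-yl]ethenyl}bis(2-methylpropyl)alumane | C=C(c1ccc(OCOC)c2c(OC)cccc12)[Al](CC(C)C)CC(C)C | intermediate (not isolated)
20 | 1-(1-bromoethenyl)-5-methoxy-4-(methoxymethoxy)naphthalene | C=C(Br)c1ccc(OCOC)c2c(OC)cccc12 | intermediate
21 | {1-[5-methoxy-4-(methoxymethoxy)naphthalen-1-yl]ethenyl}lithium | [Li]C(=C)c1ccc(OCOC)c2c(OC)cccc12 | intermediate (not isolated)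
22 | lithium 5-methoxy-7-(1-Ar-ethenyl)-8-Ar-bicyclo[4.2.0]octa-1,3,5-trien-7-olate (racemic diastereomer mixture) | COc1cccc2c1C(O[Li])(C(=C)c1ccc(OCOC)c3c(OC)cccc13)C2c1ccc(OCOC)c2c(OC)cccc12 | intermediate (not isolated)
23 | lithium 2-Ar-1-[6-(Ar-methylidene)-2-methoxycyclohexa-2,4-dien-1-ylidene]prop-2-en-1-olate (ring-opened o-quinodimethane; oxido group outward) | COC1=CC=CC(=Cc2ccc(OCOC)c3c(OC)cccc23)C1=C(O[Li])C(=C)c1ccc(OCOC)c2c(OC)cccc12 | intermediate (not isolated)
24 | lithium 8-methoxy-2,4-bis(Ar)-3,4-dihydronaphthalen-1-olate (racemic) | COc1cccc2c1C(O[Li])=C(c1ccc(OCOC)c3c(OC)cccc13)CC2c1ccc(OCOC)c2c(OC)cccc12 | intermediate (not isolated)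
25 | 8-methoxy-2,4-bis[5-methoxy-4-(methoxymethoxy)naphthalen-1-yl]-3,4-dihydronaphthalen-1(2H)-one (racemic diastereomer mixture) | COc1cccc2c1C(=O)C(c1ccc(OCOC)c3c(OC)cccc13)CC2c1ccc(OCOC)c2c(OC)cccc12 | intermediate
26 | potassium 8-methoxy-2,4-bis(Ar)-3,4-dihydronaphthalen-1-olate (racemic) | COc1cccc2c1C(O[K])=C(c1ccc(OCOC)c3c(OC)cccc13)CC2c1ccc(OCOC)c2c(OC)cccc12 | intermediate (not isolated)
27 | 2-bromo-8-methoxy-2,4-bis(Ar)-3,4-dihydronaphthalen-1(2H)-one (racemic diastereomer mixture) | COc1cccc2c1C(=O)C(Br)(c1ccc(OCOC)c3c(OC)cccc13)CC2c1ccc(OCOC)c2c(OC)cccc12 | intermediate (not isolated)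
28 | 8-methoxy-2,4-bis(Ar)naphthalen-1(4H)-one (racemic) | COc1cccc2c1C(=O)C(c1ccc(OCOC)c3c(OC)cccc13)=CC2c1ccc(OCOC)c2c(OC)cccc12 | intermediate (not isolated)
29 | 8-methoxy-2,4-bis[5-methoxy-4-(methoxymethoxy)naphthalen-1-yl]naphthalen-1-ol | COc1cccc2c(-c3ccc(OCOC)c4c(OC)cccc34)cc(-c3ccc(OCOC)c4c(OC)cccc34)c(O)c12 | intermediate
30 | 2,4-bis(4-hydroxy-5-methoxynaphthalen-1-yl)-8-methoxynaphthalen-1-ol (CNP0528831.0) | COc1cccc2c(-c3cc(-c4ccc(O)c5c(OC)cccc45)c4cccc(OC)c4c3O)ccc(O)c12 | target

Total step count: 14. Longest linear sequence: 9 steps (steps 4–9 and 12–14, from naphthalene-1,8-diol).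

Steps most likely to fail

1. Step 12. The vinyllithium may act as a base instead of adding. The ring-opened anion may also be protonated or add to a second molecule before it cyclizes, for instance if the C4 aryl group turns inward and slows the 6π closure. The fallback sets out from 8 and 10 and returns at 30; it makes both biaryl bonds by cross-coupling on a preformed ring B. 8 is brominated twice (NBS, 2 equiv, MeCN, 0 °C) to 2,4-dibromo-8-methoxynaphthalen-1-ol F1 and protected (NaH, MOMCl, DMF) as 2,4-dibromo-8-methoxy-1-(methoxymethoxy)naphthalene F2. 10 is converted by Miyaura borylation (B2pin2, Pd(dppf)Cl2, KOAc, dioxane, 90 °C) into 2-[5-methoxy-4-(methoxymethoxy)naphthalen-1-yl]-4,4,5,5-tetramethyl-1,3,2-dioxaborolane F3. Twofold Suzuki–Miyaura coupling of F2 with F3 (Pd(OAc)2, SPhos, K3PO4, toluene/water, 100 °C) should give 8-methoxy-1-(methoxymethoxy)-2,4-bis[5-methoxy-4-(methoxymethoxy)naphthalen-1-yl]naphthalene F4. The acid methanolysis of step 14 would then remove all three acetals to give 30.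

2. Step 9. The hindered, aryl-conjugated ketene silyl acetal may trap the aryne too slowly, so that butyllithium or aryllithium adds to the aryne instead, or the aryl anion may be protonated before the four-membered ring closes. The fallback sets out from 11 and 6 and returns at 16; it swaps the ketene acetal for an aldehyde enolate. 11 is reduced (i-Bu2AlH, toluene, –78 °C) to 2-[5-methoxy-4-(methoxymethoxy)naphthalen-1-yl]acetaldehyde F5. Deprotonation (LiN(SiMe3)2, THF, –78 °C) gives lithium 2-[5-methoxy-4-(methoxymethoxy)naphthalen-1-yl]ethen-1-olate F6, which is combined with 6 and n-BuLi so that aryne 14 is taken up by enolate [2+2] cycloaddition. The enolate carbon attacks the aryne carbon remote from the methoxy group and the aryl anion closes onto the aldehyde carbonyl, giving after aq. NH4Cl work-up 5-methoxy-8-[5-methoxy-4-(methoxymethoxy)naphthalen-1-yl]bicyclo[4.2.0]octa-1,3,5-trien-7-ol F7. Oxidation of the alcohol (DMP, NaHCO3, CH2Cl2, 0 °C) gives 16.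

3. Step 13. Halogenation at the hindered, fully substituted C2 may be incomplete or divert to an electron-rich naphthalene ring, and the naphthol may be over-oxidized once it has formed. The fallback sets out from 25 and returns at 29; it replaces halogenation and elimination by a palladium-mediated dehydrosilylation. Potassium enolate 26 (KN(SiMe3)2, THF, –78 °C) is trapped with Me3SiCl as {[8-methoxy-2,4-bis(5-methoxy-4-(methoxymethoxy)naphthalen-1-yl)-3,4-dihydronaphthalen-1-yl]oxy}trimethylsilane F8. Saegusa–Ito oxidation (Pd(OAc)2, MeCN, rt) should give dienone 28, which tautomerizes to 29 on treatment with Et3N.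

Further compounds
F1 | step 12 | 2,4-dibromo-8-methoxynaphthalen-1-ol | COc1cccc2c(Br)cc(Br)c(O)c12
F2 | step 12 | 2,4-dibromo-8-methoxy-1-(methoxymethoxy)naphthalene | COCOc1c(Br)cc(Br)c2cccc(OC)c12
F3 | step 12 | 2-[5-methoxy-4-(methoxymethoxy)naphthalen-1-yl]-4,4,5,5-tetramethyl-1,3,2-dioxaborolane | COCOc1ccc(B2OC(C)(C)C(C)(C)O2)c2cccc(OC)c12
F4 | step 12 | 8-methoxy-1-(methoxymethoxy)-2,4-bis[5-methoxy-4-(methoxymethoxy)naphthalen-1-yl]naphthalene | COCOc1c(-c2ccc(OCOC)c3c(OC)cccc23)cc(-c2ccc(OCOC)c3c(OC)cccc23)c2cccc(OC)c12
F5 | step 9 | 2-[5-methoxy-4-(methoxymethoxy)naphthalen-1-yl]acetaldehyde | COCOc1ccc(CC=O)c2cccc(OC)c12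
F6 | step 9 | lithium 2-[5-methoxy-4-(methoxymethoxy)naphthalen-1-yl]ethen-1-olate (E/Z mixture) | COCOc1ccc(C=CO[Li])c2cccc(OC)c12
F7 | step 9 | 5-methoxy-8-[5-methoxy-4-(methoxymethoxy)naphthalen-1-yl]bicyclo[4.2.0]octa-1,3,5-trien-7-ol (racemic diastereomer mixture) | COc1cccc2c1C(O)C2c1ccc(OCOC)c2c(OC)cccc12
F8 | step 13 | {[8-methoxy-2,4-bis(5-methoxy-4-(methoxymethoxy)naphthalen-1-yl)-3,4-dihydronaphthalen-1-yl]oxy}trimethylsilane (racemic) | COc1cccc2c1C(O[Si](C)(C)C)=C(c1ccc(OCOC)c3c(OC)cccc13)CC2c1ccc(OCOC)c2c(OC)cccc12
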